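Green, the earlier closed flask, is your ledger for the starting material, the limiting reagent, and from it you must choose between dusk and midnight.

| setting | green | dusk | midnight |
|---|---|---|---|
| starting material | 3 M | 3.0 M | 3.0 M |
| remark | run made earlier | one stirred flow tank at steady state, fed with the mixture as stated, mean residence time 2.0 min | everything together in a closed stirred flask, run for 2.0 min |
| time |  |  | 2.0 min |

green run (percent of the starting material charged)

| time / s | target / % | over-reaction product / % |
|---|---|---|
| 10.0 | 51.5 | 2.8 |
| 12.0 | 52.9 | 3.0 |
| 20.0 | 54.4 | 5.7 |
| 30.0 | 50.5 | 10.2 |
| 50.0 | 44.3 | 17.1 |
| 80.0 | 34.4 | 27.4 |

(scatter of a reading: 0.5 percentage points)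

1. the set-up with the highest share of target in all that became target or over-reaction product, at the outlet or at the end ("none" if the first two lie within 2 percentage points) (dusk / midnight / none)
2. share of target in all that became target or over-reaction product, at the outlet or at the end, dusk
3. share of target in all that became target or over-reaction product, at the outlet or at the end, midnight

- the stated concentrations are those of everything mixed, before any reaction; amounts are the same in each set-up
- the earlier runs were made in a closed, stirred flask
- a reading or a percentage of target counts all its forms, free or not

Enter the charge line by line. At 80.0 s green books 34.4% as target and 27.4% as over-reaction product, together 61.8%, so 38.2% stands on neither reading. At 30.0 s the two came to 60.7%, a gain of just 1.1 percentage points since then, so I treat the later ledger as one moving entry: target passing into over-reaction product.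

I read the fall as an exponential, which is my assumption of plain first-order loss. The target readings fall from 54.4% at 20.0 s to 34.4% at 80.0 s, which reads as 0.00764 s⁻¹, the loss constant: the fraction of target lost per unit time, a value with the scatter of those readings.

Integrating that rate from 80.0 s with the total held gives midnight a share of 41.0%. In dusk, steady state with that first-order loss makes [over-reaction product]/[target] equal the loss constant times the residence time, 0.917, whatever amount formed, so I reckon the share at 52.2%. I commit to dusk, ahead by 11 points, more than the margin of 2 points.

The forecast, which differs, says none, with 33% for dusk and 34% for midnight, reading the loss as “zero order in target, meaning a saturated catalyst”. The flask gives dusk, with 52.5% for dusk and 41.7% for midnight.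

    starting material → target (k = 0.140 s⁻¹)
    starting material + target ⇌ idle adduct, settled at all times (K = 0.140 M⁻¹)
    intermediate A ⇌ intermediate B (K = 0.901, k = 0.00634 s⁻¹)
    starting material → intermediate A (k = 0.0876 s⁻¹)
    target → over-reaction product (k = 0.00766 s⁻¹)

In midnight, starting material first went to target and intermediate A, with half-lives of 0.083 min and 0.13 min by each path on its own. Target then passed to over-reaction product, free target having a half-life of 1.5 min by that step on its own, while intermediate A fed intermediate B, and the end held 25.6% target, 24.2% intermediate A and 14.3% intermediate B, each as a percentage of the charge. Run on to 20.0 min, the same exponential gives midnight a share of 0.0107%; the flask left that long shows 0.0106%.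

The earlier runs and the new flask are simulated from invented constants.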